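Read this before you add catalyst.

| flask | starting material | second substrate | free catalyst | remark |
|---|---|---|---|---|
| Thursday's | 1.5 M | 3 M | 1.5 mM | run made earlier |
| Friday's | 1.5 M | 3 M | 2.2 mM | run made earlier |
| Sunday's | 0.75 M | 3 M | 3 mM | run made earlier |
| flask | 1.5 M | 3.00 M | 3.0 mM |  |

| run | time / d | target / % |
|---|---|---|
| Thursday's | 0.500 | 10 |
| Thursday's | 1.04 | 16 |
| Thursday's | 1.67 | 24 |
| Thursday's | 2.08 | 18 |
| Thursday's | 2.50 | 23 |
| Thursday's | 3.00 | 26 |
| Thursday's | 4.00 | 23 |
| Friday's | 0.208 | 9 |
| Friday's | 0.500 | 13 |
| Friday's | 1.04 | 16 |
| Friday's | 1.67 | 20 |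
| Friday's | 2.00 | 23 |
| Friday's | 3.00 | 23 |
| Friday's | 4.00 | 26 |
| Sunday's | 0.625 | 20 |
| Sunday's | 1.25 | 23 |
| Sunday's | 2.00 | 27 |
| Sunday's | 3.00 | 26 |
| Sunday's | 4.00 | 24 |

(scatter of a reading: 2 percentage points)

1. factor on the rate of making target when 10% of the starting material are converted if second substrate is charged twice over
2. factor on the rate when 10% of the starting material are converted if free catalyst is charged at 30 mM instead

- no earlier run changes the charge of second substrate; that part of a forecast is a guess

1. This flask holds starting material, second substrate and free catalyst at 3.0 mM.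

2. When you come, expect target near the earlier runs: Thursday's, Friday's and Sunday's read 23%, 26% and 24% at 4.00 d.

3. I take early readings as rates. At 0.500 d, Thursday's run reads 10% on 1.5 mM of catalyst and Friday's reads 13% on 2.2 mM.

4. The logarithm of the first ratio over that of the second gives 0.685. I call this n, the catalyst order: the rise in the logarithm of the rate per rise in the logarithm of the catalyst. With a scatter of 2 percentage points, it is a loose reading.

5. Going to 30 mM is one power of ten, so I expect a factor of 4.84, not ten. No run varies second substrate, so I give no factor for it.

6. The forecast says 2.4 and 9, holding that “the relaxation rate is roughly first order in catalyst”, where I expect 4.84 for the catalyst.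

    starting material + free catalyst ⇌ catalyst intermediate A (K = 0.570 /M, k = 0.750 /M/min)
    catalyst intermediate A ⇌ free catalyst + target (K = 0.590 M, k = 1.30 /min)
    second substrate + free catalyst ⇌ catalyst intermediate B (K = 0.530 /M, k = 1.30 /M/min)
    catalyst intermediate B → free catalyst + second product (k = 0.730 /min)
    2 catalyst intermediate A ⇌ resting dimer, settled at all times (K = 3700 /M)

7. This flask gives 0.824 for doubled second substrate and 4.93 for 30 mM, so n between the two catalyst charges is 0.693. At 3.00 d, the half-life of starting material by the forward step alone is 0.91 d, shorter than the time gone, yet 75% of the starting material is left. Counting each resting dimer as two, that dimer holds 35.3% of the catalyst in this flask at 0.300 d, and 70.2% with 30 mM at the same conversion.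

All runs are simulated from invented constants; noise was put on by code.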